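**Retrosynthetic overview**
1. Last disconnection: the aryl ether C–O bond, made by Mitsunobu reaction of umbelliferone 22 with the only primary hydroxyl of tetraol 21.
2. Key disconnection: the bond between the acyclic tertiary carbinol carbon (C3 of the pentyl chain) and the neighbouring chain CH2 (C4), made by lithiation–borylation–oxidation of benzoate 16 with ring boronic ester 13.
3. Enabling feature: that carbinol carbon bears OH, CH3 and a CH2CH2O arm, so it is C3 of butane-1,3-diol with its hydrogen replaced by carbon. The (R)-diol supplies oxygen, methyl and configuration; its C–H is lithiated next to the ester oxygen, and boron returns the oxygen after a stereospecific C–C shift.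
4. No ring is built: the cyclohexane is that of (S)-3-hydroxy-2,2-dimethylcyclohexanone 1 and the coumarin that of 22. The two further ring stereocentres follow from C3 of 1 by anti epoxidation of a vinyl diene and hydroxyl-directed trans-diaxial hydride opening.

Key step: step 12

Remark: 1, 14 and 22 are taken as purchased materials, enantiopure where chiral; no other assumption is needed.

Step 1
Reactants: 1 (S)-3-hydroxy-2,2-dimethylcyclohexan-1-one
Product: 2 (S)-3-[(tert-butyldimethylsilyl)oxy]-2,2-dimethylcyclohexan-1-one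
Conditions: TBSCl, imidazole, DMF, rt
Reagents that add atoms: tert-butyldimethylsilyl chloride, CC(C)(C)[Si](C)(C)Cl
Why: Silyl ether formation should protect the secondary hydroxyl against the strong bases of steps 2 and 3 without touching the stereocentre.

Step 2
Reactants: 2 (S)-3-[(tert-butyldimethylsilyl)oxy]-2,2-dimethylcyclohexan-1-one
Product: 4 (3S,6RS)-3-[(tert-butyldimethylsilyl)oxy]-2,2,6-trimethylcyclohexan-1-one, via lithium enolate 3 (not isolated)
Conditions: LiN(iPr)2, THF, −78 °C; then MeI, −78 → 0 °C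
Reagents that add atoms: iodomethane, CI
Why: Enolate alkylation: the ketone can enolise only towards C6 because C2 is quaternary, so methylation should occur there, and the new C6 stereocentre may form as a mixture because it becomes sp2 in step 3.

Step 3
Reactants: 4 (3S,6RS)-3-[(tert-butyldimethylsilyl)oxy]-2,2,6-trimethylcyclohexan-1-one
Product: 6 (5S)-5-[(tert-butyldimethylsilyl)oxy]-2,6,6-trimethylcyclohex-1-en-1-yl trifluoromethanesulfonate, via potassium enolate 5 (not isolated)
Conditions: KN(SiMe3)2, THF, −78 → 0 °C; then PhNTf2, 0 °C → rt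
Reagents that add atoms: N-phenylbis(trifluoromethanesulfonimide), O=S(=O)(N(c1ccccc1)S(=O)(=O)C(F)(F)F)C(F)(F)F
Why: Enol triflate formation by O-sulfonylation of the only available, tetrasubstituted enolate should give the vinyl electrophile and removes the C6 stereocentre.

Step 4
Reactants: 6 (5S)-5-[(tert-butyldimethylsilyl)oxy]-2,6,6-trimethylcyclohex-1-en-1-yl trifluoromethanesulfonate
Product: 7 tert-butyldimethyl{[(1S)-2,2,4-trimethyl-3-vinylcyclohex-3-en-1-yl]oxy}silane
Conditions: tributyl(vinyl)stannane, Pd(PPh3)4 (cat.), LiCl, THF, 65 °C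
Reagents that add atoms: tributyl(vinyl)stannane, C=C[Sn](CCCC)(CCCC)CCCC
Why: Stille cross-coupling of the enol triflate with the vinylstannane should install the two carbons of the future ethylene tether as a vinyl group and give the 1,3-diene.

Step 5
Reactants: 7 tert-butyldimethyl{[(1S)-2,2,4-trimethyl-3-vinylcyclohex-3-en-1-yl]oxy}silane
Product: 8 tert-butyldimethyl{[(1R,3S,6S)-2,2,6-trimethyl-1-vinyl-7-oxabicyclo[4.1.0]heptan-3-yl]oxy}silane
Conditions: mCPBA, NaHCO3, CH2Cl2, 0 °C
Reagents that add atoms: 3-chloroperbenzoic acid, OOC(=O)c1cccc(Cl)c1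
Why: Peracid (Prilezhaev) epoxidation should occur at the electron-rich tetrasubstituted ring alkene rather than the vinyl group, and both new stereocentres are set by attack anti to the silyloxy group, because in the half-chair with equatorial OTBS the pseudoaxial allylic methyl group screens the face that carries the oxygen substituent.

Step 6
Reactants: 8 tert-butyldimethyl{[(1R,3S,6S)-2,2,6-trimethyl-1-vinyl-7-oxabicyclo[4.1.0]heptan-3-yl]oxy}silane
Product: 9 (1R,3S,6S)-2,2,6-trimethyl-1-vinyl-7-oxabicyclo[4.1.0]heptan-3-ol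
Conditions: Bu4NF, THF, 0 °C → rt
Reagents that add atoms: none
Why: Fluoride-mediated desilylation should free the hydroxyl that has to direct step 7, the epoxide being stable to these mildly basic conditions.

Step 7
Reactants: 9 (1R,3S,6S)-2,2,6-trimethyl-1-vinyl-7-oxabicyclo[4.1.0]heptan-3-ol
Product: 10 (1S,2R,4S)-1,3,3-trimethyl-2-vinylcyclohexane-1,4-diol
Conditions: LiAlH4, THF, 0 °C → rt; aqueous NaOH work-up
Reagents that add atoms: none
Why: Hydroxyl-directed hydride opening of an epoxy alcohol: the alkoxyaluminate at the axial C3 oxygen should deliver hydride intramolecularly to the allylic tertiary epoxide carbon C1 in a trans-diaxial opening anti to the epoxide oxygen, which sets the new C–H stereocentre with inversion so that the vinyl group ends cis to the retained tertiary hydroxyl and trans to the secondary one.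

Step 8
Reactants: 10 (1S,2R,4S)-1,3,3-trimethyl-2-vinylcyclohexane-1,4-diol
Product: 11 {[(1S,2R,4S)-1,3,3-trimethyl-2-vinylcyclohexane-1,4-diyl]bis(oxy)}bis(triethylsilane)
Conditions: TESOTf, 2,6-lutidine, CH2Cl2, −78 → 0 °C
Reagents that add atoms: triethylsilyl trifluoromethanesulfonate, CC[Si](CC)(CC)OS(=O)(=O)C(F)(F)F
Why: Silyl ether formation with the reactive silyl triflate should cap both the hindered secondary and the tertiary hydroxyl, which must not quench the organolithium or bind boron in step 12.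

Step 9
Reactants: 11 {[(1S,2R,4S)-1,3,3-trimethyl-2-vinylcyclohexane-1,4-diyl]bis(oxy)}bis(triethylsilane)
Product: 13 5,5-dimethyl-2-{2-[(1R,3S,6S)-2,2,6-trimethyl-3,6-bis(triethylsilyloxy)cyclohexyl]ethyl}-1,3,2-dioxaborinane, via catechol boronate 12 (not isolated)
Conditions: catecholborane, RhCl(PPh3)3 (cat.), THF, rt; then 2,2-dimethylpropane-1,3-diol, rt
Reagents that add atoms: catecholborane, [H]B1Oc2ccccc2O1; 2,2-dimethylpropane-1,3-diol, OCC(C)(C)CO
Why: Rhodium-catalysed anti-Markovnikov hydroboration of the terminal alkene followed by diol exchange (transesterification) should place boron on the terminal carbon and give the neopentyl glycol boronic ester needed for the key step; no stereocentre is formed.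

Step 10
Reactants: 14 (R)-butane-1,3-diol
Product: 15 (R)-4-[(triisopropylsilyl)oxy]butan-2-ol
Conditions: TIPSCl, imidazole, CH2Cl2, 0 °C
Reagents that add atoms: triisopropylsilyl chloride, CC(C)[Si](Cl)(C(C)C)C(C)C
Why: Selective silyl ether formation at the primary hydroxyl of the 1,3-diol should leave the secondary carbinol free, and the bulky TIPS group is chosen because it resists migration to carbon in the organolithium of step 12.

Step 11
Reactants: 15 (R)-4-[(triisopropylsilyl)oxy]butan-2-ol
Product: 16 (S)-4-[(triisopropylsilyl)oxy]butan-2-yl 2,4,6-triisopropylbenzoate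
Conditions: 2,4,6-triisopropylbenzoic acid, PPh3, DIAD, THF, 0 °C → rt
Reagents that add atoms: 2,4,6-triisopropylbenzoic acid, CC(C)c1cc(C(C)C)c(C(=O)O)c(C(C)C)c1
Why: Mitsunobu esterification with the hindered benzoic acid should give the (S)-benzoate by SN2 inversion of the (R)-carbinol, which fixes the configuration that the key step transfers.

Step 12
Reactants: 16 (S)-4-[(triisopropylsilyl)oxy]butan-2-yl 2,4,6-triisopropylbenzoate; 13 5,5-dimethyl-2-{2-[(1R,3S,6S)-2,2,6-trimethyl-3,6-bis(triethylsilyloxy)cyclohexyl]ethyl}-1,3,2-dioxaborinane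
Product: 20 (3R)-3-methyl-5-[(1R,3S,6S)-2,2,6-trimethyl-3,6-bis(triethylsilyloxy)cyclohexyl]-1-(triisopropylsilyloxy)pentan-3-ol, via lithiated benzoate 17 (not isolated), via boronate complex 18 (not isolated), via tertiary boronic ester 19 (not isolated)
Conditions: sBuLi, TMEDA, cyclopentyl methyl ether, −60 °C; then 13, −60 → 50 °C; then NaOH, H2O2, THF–H2O, 0 °C → rt
Reagents that add atoms: hydrogen peroxide, OO
Why: Lithiation–borylation–oxidation: sBuLi/TMEDA removes the carbinol hydrogen of 16 next to the ester oxygen to give the configurationally stable tertiary organolithium 17 with retention, which adds to the boron of 13 with retention to give boronate complex 18; on warming, the ring-bearing ethyl group shifts from boron to carbon anti to the departing triisopropylbenzoate (1,2-metallate rearrangement with inversion), forming the C–C bond in tertiary boronic ester 19, whose C–B bond is then oxidised with retention. The closest known reaction type is the lithiation–borylation of secondary dialkyl 2,4,6-triisopropylbenzoates with primary neopentyl glycol boronic esters, which gives tertiary boronic esters and, after oxidation, tertiary alcohols. No ring is closed. The one new stereocentre, the fully substituted carbinol carbon, is controlled solely by the configuration of the (S)-benzoate: the net result is replacement of its hydrogen by the carbon group with retention, which gives the (R)-alcohol. The step needs deprotonation instead of carbonyl attack, a carbanion that neither racemises nor suffers silyl migration, and irreversible capture by boron; these are secured by the 2,4,6-triisopropyl shielding, the low temperature in cyclopentyl methyl ether, the bulky TIPS ether and the unhindered primary boronic ester, while the silyl ethers of 13 are inert to the reagents.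

Step 13
Reactants: 20 (3R)-3-methyl-5-[(1R,3S,6S)-2,2,6-trimethyl-3,6-bis(triethylsilyloxy)cyclohexyl]-1-(triisopropylsilyloxy)pentan-3-ol
Product: 21 (3R)-5-[(1R,3S,6S)-3,6-dihydroxy-2,2,6-trimethylcyclohexyl]-3-methylpentane-1,3-diol
Conditions: Bu4NF, THF, rt → 50 °C
Reagents that add atoms: none
Why: Global fluoride-mediated desilylation should remove the TIPS ether and both triethylsilyl ethers in one operation to expose the tetraol; no stereocentre is affected.

Step 14
Reactants: 21 (3R)-5-[(1R,3S,6S)-3,6-dihydroxy-2,2,6-trimethylcyclohexyl]-3-methylpentane-1,3-diol; 22 7-hydroxy-2H-chromen-2-one (umbelliferone)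
Product: 23 7-{[(3R)-5-[(1R,3S,6S)-3,6-dihydroxy-2,2,6-trimethylcyclohexyl]-3-hydroxy-3-methylpentyl]oxy}-2H-chromen-2-one (target)
Conditions: PPh3, DIAD, THF, 0 °C → rt
Reagents that add atoms: none
Why: Mitsunobu etherification: the acidic phenol should be alkylated by the only primary alcohol, since the tertiary alcohols and the hindered axial secondary alcohol do not form reactive oxyphosphonium ions, and no stereocentre is involved.

**Compound list**
1 | (S)-3-hydroxy-2,2-dimethylcyclohexan-1-one | CC1(C)C(=O)CCC[C@@H]1O | starting material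
2 | (S)-3-[(tert-butyldimethylsilyl)oxy]-2,2-dimethylcyclohexan-1-one | CC1(C)C(=O)CCC[C@@H]1O[Si](C)(C)C(C)(C)C | intermediate
3 | lithium (5S)-5-[(tert-butyldimethylsilyl)oxy]-6,6-dimethylcyclohex-1-en-1-olate | CC1(C)C([O-])=CCC[C@@H]1O[Si](C)(C)C(C)(C)C.[Li+] | intermediate
4 | (3S,6RS)-3-[(tert-butyldimethylsilyl)oxy]-2,2,6-trimethylcyclohexan-1-one | CC1(C)C(=O)C(C)CC[C@@H]1O[Si](C)(C)C(C)(C)C | intermediate
5 | potassium (5S)-5-[(tert-butyldimethylsilyl)oxy]-2,6,6-trimethylcyclohex-1-en-1-olate | CC1(C)C([O-])=C(C)CC[C@@H]1O[Si](C)(C)C(C)(C)C.[K+] | intermediate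
6 | (5S)-5-[(tert-butyldimethylsilyl)oxy]-2,6,6-trimethylcyclohex-1-en-1-yl trifluoromethanesulfonate | CC1(C)C(OS(=O)(=O)C(F)(F)F)=C(C)CC[C@@H]1O[Si](C)(C)C(C)(C)C | intermediate
7 | tert-butyldimethyl{[(1S)-2,2,4-trimethyl-3-vinylcyclohex-3-en-1-yl]oxy}silane | CC1(C)C(C=C)=C(C)CC[C@@H]1O[Si](C)(C)C(C)(C)C | intermediate
8 | tert-butyldimethyl{[(1R,3S,6S)-2,2,6-trimethyl-1-vinyl-7-oxabicyclo[4.1.0]heptan-3-yl]oxy}silane | CC1(C)[C@@]2(C=C)O[C@@]2(C)CC[C@@H]1O[Si](C)(C)C(C)(C)C | intermediate
9 | (1R,3S,6S)-2,2,6-trimethyl-1-vinyl-7-oxabicyclo[4.1.0]heptan-3-ol | CC1(C)[C@@]2(C=C)O[C@@]2(C)CC[C@@H]1O | intermediate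
10 | (1S,2R,4S)-1,3,3-trimethyl-2-vinylcyclohexane-1,4-diol | CC1(C)[C@@H](C=C)[C@@](C)(O)CC[C@@H]1O | intermediate
11 | {[(1S,2R,4S)-1,3,3-trimethyl-2-vinylcyclohexane-1,4-diyl]bis(oxy)}bis(triethylsilane) | CC1(C)[C@@H](C=C)[C@@](C)(O[Si](CC)(CC)CC)CC[C@@H]1O[Si](CC)(CC)CC | intermediate
12 | 2-{2-[(1R,3S,6S)-2,2,6-trimethyl-3,6-bis(triethylsilyloxy)cyclohexyl]ethyl}-1,3,2-benzodioxaborole | CC1(C)[C@@H](CCB2Oc3ccccc3O2)[C@@](C)(O[Si](CC)(CC)CC)CC[C@@H]1O[Si](CC)(CC)CC | intermediate
13 | 5,5-dimethyl-2-{2-[(1R,3S,6S)-2,2,6-trimethyl-3,6-bis(triethylsilyloxy)cyclohexyl]ethyl}-1,3,2-dioxaborinane | CC1(C)[C@@H](CCB2OCC(C)(C)CO2)[C@@](C)(O[Si](CC)(CC)CC)CC[C@@H]1O[Si](CC)(CC)CC | intermediate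
14 | (R)-butane-1,3-diol | C[C@@H](O)CCO | starting material
15 | (R)-4-[(triisopropylsilyl)oxy]butan-2-ol | C[C@@H](O)CCO[Si](C(C)C)(C(C)C)C(C)C | intermediate
16 | (S)-4-[(triisopropylsilyl)oxy]butan-2-yl 2,4,6-triisopropylbenzoate | C[C@H](OC(=O)c1c(C(C)C)cc(C(C)C)cc1C(C)C)CCO[Si](C(C)C)(C(C)C)C(C)C | intermediate
17 | (S)-2-lithio-4-[(triisopropylsilyl)oxy]butan-2-yl 2,4,6-triisopropylbenzoate | C[C@]([Li])(OC(=O)c1c(C(C)C)cc(C(C)C)cc1C(C)C)CCO[Si](C(C)C)(C(C)C)C(C)C | intermediate
18 | lithium boronate complex of 17 and 13 (tetracoordinate boron carrying the carbinol carbon of 17 and the ethyl chain of 13) | C[C@]([B-]1(CC[C@@H]2C(C)(C)[C@@H](O[Si](CC)(CC)CC)CC[C@]2(C)O[Si](CC)(CC)CC)OCC(C)(C)CO1)(OC(=O)c1c(C(C)C)cc(C(C)C)cc1C(C)C)CCO[Si](C(C)C)(C(C)C)C(C)C.[Li+] | intermediate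
19 | 5,5-dimethyl-2-{(3S)-3-methyl-5-[(1R,3S,6S)-2,2,6-trimethyl-3,6-bis(triethylsilyloxy)cyclohexyl]-1-(triisopropylsilyloxy)pentan-3-yl}-1,3,2-dioxaborinane | C[C@@](B1OCC(C)(C)CO1)(CC[C@@H]2C(C)(C)[C@@H](O[Si](CC)(CC)CC)CC[C@]2(C)O[Si](CC)(CC)CC)CCO[Si](C(C)C)(C(C)C)C(C)C | intermediate
20 | (3R)-3-methyl-5-[(1R,3S,6S)-2,2,6-trimethyl-3,6-bis(triethylsilyloxy)cyclohexyl]-1-(triisopropylsilyloxy)pentan-3-ol | CC1(C)[C@@H](CC[C@@](C)(O)CCO[Si](C(C)C)(C(C)C)C(C)C)[C@@](C)(O[Si](CC)(CC)CC)CC[C@@H]1O[Si](CC)(CC)CC | intermediate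
21 | (3R)-5-[(1R,3S,6S)-3,6-dihydroxy-2,2,6-trimethylcyclohexyl]-3-methylpentane-1,3-diol | CC1(C)[C@@H](CC[C@@](C)(O)CCO)[C@@](C)(O)CC[C@@H]1O | intermediate
22 | 7-hydroxy-2H-chromen-2-one (umbelliferone) | Oc1ccc2ccc(=O)oc2c1 | starting material
23 | 7-{[(3R)-5-[(1R,3S,6S)-3,6-dihydroxy-2,2,6-trimethylcyclohexyl]-3-hydroxy-3-methylpentyl]oxy}-2H-chromen-2-one | CC1(C)[C@@H](CC[C@@](C)(O)CCOc2ccc3ccc(=O)oc3c2)[C@@](C)(O)CC[C@@H]1O | target

**Step count**
Total: 14 steps. Longest linear sequence: 12 steps (steps 1–9, then 12, 13 and 14).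

**Steps most likely to fail**

Step 7. Undirected conjugate (SN2′) hydride attack at the vinyl terminus, or aluminium-induced ionisation and rearrangement of the tertiary allylic epoxide, may outrun the intramolecular delivery. The fallback sets out from silyl ether 8 and uses a π-allylpalladium instead of an aluminium alkoxide. Hydrogenolysis of the alkenyloxirane with HCO2H and Et3N, catalysed by Pd2(dba)3 and PBu3 in dioxane, should transfer hydride to the fully substituted allyl terminus on the face opposite the departing oxygen. This should give (1S,2R,4S)-4-[(tert-butyldimethylsilyl)oxy]-1,3,3-trimethyl-2-vinylcyclohexan-1-ol F1. Bu4NF in THF should then remove the silyl group, and the route is rejoined at 10.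

Step 12. Slow or reversible boronate-complex formation by the hindered tertiary organolithium, or its decomposition before capture, may leave 13 unconsumed. The fallback sets out from 11 and builds the carbinol by cross-coupling and asymmetric epoxidation.
- Hydroboration with 9-BBN in THF should give 9-{2-[(1R,3S,6S)-2,2,6-trimethyl-3,6-bis(triethylsilyloxy)cyclohexyl]ethyl}-9-borabicyclo[3.3.1]nonane F2.
- Suzuki–Miyaura coupling with purchased (E)-3-iodobut-2-en-1-ol (Pd(dppf)Cl2, Cs2CO3, DMF–H2O) should give (2E)-3-methyl-5-[(1R,3S,6S)-2,2,6-trimethyl-3,6-bis(triethylsilyloxy)cyclohexyl]pent-2-en-1-ol F3.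
- Sharpless asymmetric epoxidation (Ti(OiPr)4, D-(−)-diethyl tartrate, tBuOOH, CH2Cl2, −20 °C) should give [(2R,3R)-3-methyl-3-{2-[(1R,3S,6S)-2,2,6-trimethyl-3,6-bis(triethylsilyloxy)cyclohexyl]ethyl}oxiran-2-yl]methanol F4.
- Hydroxyl-directed opening at C2 with NaAlH2(OCH2CH2OMe)2 in THF should give (3R)-3-methyl-5-[(1R,3S,6S)-2,2,6-trimethyl-3,6-bis(triethylsilyloxy)cyclohexyl]pentane-1,3-diol F5.
- Bu4NF should then remove the two silyl groups, and the route is rejoined at 21.

Step 14. Loss of site selectivity among the four hydroxyls, or sluggish activation of the primary alcohol next to the free tertiary carbinol, may erode the etherification. The fallback sets out from 21 and replaces the redox condensation by sulfonate displacement. Selective sulfonylation of the primary hydroxyl (TsCl, pyridine, 0 °C) should give (3R)-5-[(1R,3S,6S)-3,6-dihydroxy-2,2,6-trimethylcyclohexyl]-3-hydroxy-3-methylpentyl 4-methylbenzenesulfonate F6. Williamson etherification with 22 and K2CO3 in DMF at 60 °C should then give the target, so the route is rejoined at 23.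

Further compounds
F1 | step 7 | (1S,2R,4S)-4-[(tert-butyldimethylsilyl)oxy]-1,3,3-trimethyl-2-vinylcyclohexan-1-ol | CC1(C)[C@@H](C=C)[C@@](C)(O)CC[C@@H]1O[Si](C)(C)C(C)(C)C
F2 | step 12 | 9-{2-[(1R,3S,6S)-2,2,6-trimethyl-3,6-bis(triethylsilyloxy)cyclohexyl]ethyl}-9-borabicyclo[3.3.1]nonane | CC1(C)[C@@H](CCB2C3CCCC2CCC3)[C@@](C)(O[Si](CC)(CC)CC)CC[C@@H]1O[Si](CC)(CC)CC
F3 | step 12 | (2E)-3-methyl-5-[(1R,3S,6S)-2,2,6-trimethyl-3,6-bis(triethylsilyloxy)cyclohexyl]pent-2-en-1-ol | CC1(C)[C@@H](CC/C(C)=C/CO)[C@@](C)(O[Si](CC)(CC)CC)CC[C@@H]1O[Si](CC)(CC)CC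
F4 | step 12 | [(2R,3R)-3-methyl-3-{2-[(1R,3S,6S)-2,2,6-trimethyl-3,6-bis(triethylsilyloxy)cyclohexyl]ethyl}oxiran-2-yl]methanol | CC1(C)[C@@H](CC[C@@]2(C)O[C@@H]2CO)[C@@](C)(O[Si](CC)(CC)CC)CC[C@@H]1O[Si](CC)(CC)CC
F5 | step 12 | (3R)-3-methyl-5-[(1R,3S,6S)-2,2,6-trimethyl-3,6-bis(triethylsilyloxy)cyclohexyl]pentane-1,3-diol | CC1(C)[C@@H](CC[C@@](C)(O)CCO)[C@@](C)(O[Si](CC)(CC)CC)CC[C@@H]1O[Si](CC)(CC)CC
F6 | step 14 | (3R)-5-[(1R,3S,6S)-3,6-dihydroxy-2,2,6-trimethylcyclohexyl]-3-hydroxy-3-methylpentyl 4-methylbenzenesulfonate | CC1(C)[C@@H](CC[C@@](C)(O)CCOS(=O)(=O)c2ccc(C)cc2)[C@@](C)(O)CC[C@@H]1O
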